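**Strategy.** The cyclohexene ring (numbered C1 heptenyl, C2 CH2OH, C3 carbinol, C4/C5 epoxide, C6 carbinol) is read as a Robinson-type retron: the C3 carbinol is a former enone carbonyl, the C4–C5 epoxide a former enone C=C, and C6 a former α-oxy ketone carbon. One operation therefore joins an alkylidene β-keto ester phosphonate (C1–C4, C7 and the heptenyl chain) to a 1,4-bis(silyloxy)butan-2-one (C5, C6, C10, C11): an amine-catalysed Michael addition makes C1–C6 and sets C6, and an intramolecular Horner–Wadsworth–Emmons closure makes C4–C5 at the carbon that becomes the fully substituted epoxide centre. Epoxidation anti to the C6 silyloxy group, side-chain olefination, desaturation and hydride reduction finish the target.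

Key step: step 5

Remark on numbering: C7 is the hydroxymethyl carbon, C8/C9 the heptenyl alkene, C10–C13 the butenoic acid chain on C5 (C13 = CO2H).
Remark: the primary amine, from quinine or quinidine, is used as the pseudoenantiomer that delivers the R centre at C6.
Remark: C1 and C2 are epimer mixtures in 10–17 and are erased in step 10, so their SMILES carry no configuration at these two carbons.

Step 1
Reactants: 1 2-(diethoxyphosphoryl)acetic acid; 2 Meldrum's acid (2,2-dimethyl-1,3-dioxane-4,6-dione)
Product: 4 methyl 4-(diethoxyphosphoryl)-3-oxobutanoate, via acyl Meldrum's acid 3 (not isolated)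
Conditions: DCC, DMAP, CH2Cl2, 0 °C to rt; filter; then MeOH, reflux
Reagents that add atoms: methanol, CO
Why: Carbodiimide-mediated C-acylation of Meldrum's acid followed by methanolysis with loss of acetone and CO2 (the Meldrum's acid route to β-keto esters) should deliver the keto ester without touching the phosphonate; no stereocentre is formed.

Step 2
Reactants: 4 methyl 4-(diethoxyphosphoryl)-3-oxobutanoate; 5 (E)-oct-2-enal
Product: 6 methyl (4E)-2-[2-(diethoxyphosphoryl)acetyl]deca-2,4-dienoate (2E/2Z mixture)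
Conditions: piperidine (cat.), AcOH (cat.), 4 Å molecular sieves, CH2Cl2, 0 °C
Reagents that add atoms: none
Why: Knoevenagel condensation takes place at the C2 methylene, which lies between ketone and ester and is more acidic than the phosphonate methylene, and the enal reacts at its carbonyl group; the geometry of the new alkene is irrelevant because C1 becomes sp3 in step 5.

Step 3
Reactants: 7 butane-1,2,4-triol (racemic)
Product: 8 1,4-bis(triethylsilyloxy)butan-2-ol
Conditions: Et3SiCl (2.05 equiv), imidazole, CH2Cl2, −40 °C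
Reagents that add atoms: chlorotriethylsilane, CC[Si](Cl)(CC)CC
Why: Kinetic silylation distinguishes the two primary hydroxyl groups from the more hindered secondary one (selective silyl ether formation); the stereocentre of 7 is removed in step 4.

Step 4
Reactants: 8 1,4-bis(triethylsilyloxy)butan-2-ol
Product: 9 1,4-bis(triethylsilyloxy)butan-2-one
Conditions: Dess–Martin periodinane, pyridine, CH2Cl2, 0 °C to rt
Reagents that add atoms: none
Why: Dess–Martin oxidation of the secondary alcohol is neutral and leaves both triethylsilyl ethers intact, whereas activated DMSO would attack the primary one.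

Step 5
Reactants: 6 methyl (4E)-2-[2-(diethoxyphosphoryl)acetyl]deca-2,4-dienoate; 9 1,4-bis(triethylsilyloxy)butan-2-one
Product: 11 methyl (5R)-6-[(E)-hept-1-enyl]-2-oxo-5-(triethylsilyloxy)-4-[2-(triethylsilyloxy)ethyl]cyclohex-3-ene-1-carboxylate, via Michael adduct 10 (not isolated)
Conditions: 9-amino-9-deoxy-epi-quinine or 9-amino-9-deoxy-epi-quinidine (20 mol %, using the one that gives 10), PhCO2H (40 mol %), toluene, 0 °C to rt; then LiCl, DBU, MeCN, 0 °C
Reagents that add atoms: none
Why: The primary amine condenses with 9 to the enamine on the oxygen-bearing side (C6), which adds 1,4 to C1 of the doubly activated alkylidene keto ester 6 and, after hydrolysis, leaves diketone 10; LiCl/DBU then forms the β-keto phosphonate anion at C4, which attacks the C5 ketone and expels diethyl phosphate. The closest known reaction type is the organocatalytic Michael/intramolecular Horner–Wadsworth–Emmons (Robinson-type) cyclohexenone annulation. The single ring is closed at C4–C5 in a 6-(enolendo)-exo-trig mode. The only stereocentre that is kept, C6 (R), is fixed by the chiral amine, which shields one face of the enamine; C1 and C2 are formed as epimer mixtures and are erased in step 10. The step needs regioselection between C6 and C10 (the α-silyloxy carbon should form the more stabilised enamine), 1,4- over 1,6-addition (C1 sits next to two carbonyl groups) and closure at C4 instead of an aldol from C10 (only C4 bears the phosphonate, and the C3 carbonyl is masked as its enolate under the basic conditions).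

Step 6
Reactants: 11 cyclohexenone keto ester (name as in step 5)
Product: 12 methyl (5R)-6-[(E)-hept-1-enyl]-2-oxo-1-(phenylsulfanyl)-5-(triethylsilyloxy)-4-[2-(triethylsilyloxy)ethyl]cyclohex-3-ene-1-carboxylate (PhS trans to heptenyl)
Conditions: N-(phenylsulfanyl)succinimide, Et3N (cat.), CH2Cl2, 0 °C
Reagents that add atoms: N-(phenylsulfanyl)succinimide, O=C1CCC(=O)N1Sc1ccccc1
Why: Amine-catalysed α-sulfenylation of the β-keto ester places sulfur on C2 trans to the C1 heptenyl group, hence cis to C1–H as the later syn-elimination requires, and removes the acidic C2–H that would otherwise quench the peroxide anion of step 7.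

Step 7
Reactants: 12 sulfanyl enone (name as in step 6)
Product: 13 methyl 4-[(E)-hept-1-enyl]-2-oxo-3-(phenylsulfanyl)-5-(triethylsilyloxy)-6-[2-(triethylsilyloxy)ethyl]-7-oxabicyclo[4.1.0]heptane-3-carboxylate (epoxide trans to the silyloxy group; silyloxy carbon R)
Conditions: t-BuOOH (anhydrous, in decane), DBU, CH2Cl2, 0 °C to rt
Reagents that add atoms: tert-butyl hydroperoxide, CC(C)(C)OO
Why: In this Weitz–Scheffer epoxidation the tert-butyl peroxide anion should add to C5 anti to the adjacent pseudoaxial C6 silyloxy group and the enolate then closes on oxygen, setting C4 and C5 trans to C6–O; the nucleophilic oxidant leaves the heptenyl alkene and the sulfide untouched.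

Step 8
Reactants: 13 epoxy ketone (name as in step 7)
Product: 15 methyl 4-[(E)-hept-1-enyl]-6-[(2E)-4-methoxy-3-methyl-4-oxobut-2-enyl]-2-oxo-3-(phenylsulfanyl)-5-(triethylsilyloxy)-7-oxabicyclo[4.1.0]heptane-3-carboxylate, via epoxy aldehyde 14 (not isolated)
Conditions: (COCl)2, DMSO, CH2Cl2, −78 to −40 °C; Et3N, −78 °C; then methyl 2-(triphenylphosphoranylidene)propanoate, −78 °C to rt
Reagents that add atoms: methyl 2-(triphenylphosphoranylidene)propanoate, COC(=O)C(C)=P(c1ccccc1)(c1ccccc1)c1ccccc1
Why: Activated DMSO converts the primary triethylsilyl ether directly into the aldehyde while the hindered secondary silyl ether survives (Swern oxidation of a silyl ether), and the base-labile β,γ-epoxy aldehyde is trapped at once by the stabilised ylide in an E-selective Wittig olefination.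

Step 9
Reactants: 15 diester (name as in step 8)
Product: 16 (2E)-4-[3-[(E)-hept-1-enyl]-4-(methoxycarbonyl)-5-oxo-4-(phenylsulfanyl)-2-(triethylsilyloxy)-7-oxabicyclo[4.1.0]heptan-1-yl]-2-methylbut-2-enoic acid
Conditions: Me3SnOH, 1,2-dichloroethane, 70 °C; cold 0.1 M HCl wash
Reagents that add atoms: trimethyltin hydroxide, C[Sn](C)(C)O
Why: Trimethyltin hydroxide cleaves the unhindered side-chain methyl ester under neutral conditions (tin-mediated ester hydrolysis) while the ring ester on the quaternary carbon is shielded, so the acid can pass through step 11 as an inert carboxylate.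

Step 10
Reactants: 16 sulfanyl keto ester acid (name as in step 9)
Product: 18 (2E)-4-[3-[(E)-hept-1-enyl]-4-(methoxycarbonyl)-5-oxo-2-(triethylsilyloxy)-7-oxabicyclo[4.1.0]hept-3-en-1-yl]-2-methylbut-2-enoic acid, via sulfoxide 17 (not isolated)
Conditions: mCPBA (1.0 equiv), CH2Cl2, −78 °C; then toluene, 40 °C; used at once
Reagents that add atoms: none
Why: Sulfide oxidation at −78 °C is faster than epoxidation of any alkene, and the sulfoxide syn-elimination, for which the sulfinyl group is cis to C1–H and no other β-hydrogen exists, should give the C1=C2 alkene under neutral conditions that avoid deprotonation at C6.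

Step 11
Reactants: 18 alkylidene keto ester acid (name as in step 10)
Product: 19 (2E)-4-[3-[(E)-hept-1-enyl]-5-hydroxy-4-(hydroxymethyl)-2-(triethylsilyloxy)-7-oxabicyclo[4.1.0]hept-3-en-1-yl]-2-methylbut-2-enoic acid (C3–OH cis to C6–OSi, trans to the epoxide)
Conditions: i-Bu2AlH (6 equiv), CH2Cl2–THF, −78 °C; aq. KNaC4H4O6
Reagents that add atoms: none
Why: i-Bu2AlH, coordinated to the epoxide oxygen and barred from the opposite face by the C5 side chain and the C6 silyloxy group, should deliver hydride to C3 from the epoxide face and reduce the conjugated methyl ester 1,2 to the allylic alcohol, while the side-chain acid is held as an unreactive aluminium carboxylate at −78 °C (chelation-controlled 1,2-reduction).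

Step 12
Reactants: 19 silyl-protected triol acid (name as in step 11)
Product: 20 (2E)-4-[(1S,2R,5S,6R)-3-[(1E)-hept-1-en-1-yl]-2,5-dihydroxy-4-(hydroxymethyl)-7-oxabicyclo[4.1.0]hept-3-en-1-yl]-2-methylbut-2-enoic acid
Conditions: HF·pyridine, pyridine, THF, 0 °C
Reagents that add atoms: none
Why: Buffered fluoride cleaves the last triethylsilyl ether (desilylation) without acid or strong base that could open the epoxide or ionise the dienyl carbinol.

**Compound list**

1 | 2-(diethoxyphosphoryl)acetic acid | CCOP(=O)(OCC)CC(=O)O | starting material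
2 | Meldrum's acid (2,2-dimethyl-1,3-dioxane-4,6-dione) | CC1(C)OC(=O)CC(=O)O1 | starting material
3 | 5-[2-(diethoxyphosphoryl)-1-hydroxyethylidene]-2,2-dimethyl-1,3-dioxane-4,6-dione | CCOP(=O)(OCC)CC(O)=C1C(=O)OC(C)(C)OC1=O | intermediate (not isolated)
4 | methyl 4-(diethoxyphosphoryl)-3-oxobutanoate | CCOP(=O)(OCC)CC(=O)CC(=O)OC | intermediate
5 | (E)-oct-2-enal | CCCCC/C=C/C=O | starting material
6 | methyl (4E)-2-[2-(diethoxyphosphoryl)acetyl]deca-2,4-dienoate (2E/2Z mixture) | CCCCC/C=C/C=C(C(=O)OC)C(=O)CP(=O)(OCC)OCC | intermediate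
7 | butane-1,2,4-triol (racemic) | OCCC(O)CO | starting material
8 | 1,4-bis(triethylsilyloxy)butan-2-ol | CC[Si](CC)(CC)OCCC(O)CO[Si](CC)(CC)CC | intermediate
9 | 1,4-bis(triethylsilyloxy)butan-2-one | CC[Si](CC)(CC)OCCC(=O)CO[Si](CC)(CC)CC | intermediate
10 | methyl (4R)-2-[2-(diethoxyphosphoryl)acetyl]-3-[(E)-hept-1-enyl]-5-oxo-4,7-bis(triethylsilyloxy)heptanoate (epimers at C2 and C3 of this name) | CCCCC/C=C/C(C(C(=O)OC)C(=O)CP(=O)(OCC)OCC)[C@@H](O[Si](CC)(CC)CC)C(=O)CCO[Si](CC)(CC)CC | intermediate (not isolated)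
11 | methyl (5R)-6-[(E)-hept-1-enyl]-2-oxo-5-(triethylsilyloxy)-4-[2-(triethylsilyloxy)ethyl]cyclohex-3-ene-1-carboxylate (ester- and heptenyl-bearing carbons as epimers) | CCCCC/C=C/C1C(C(=O)OC)C(=O)C=C(CCO[Si](CC)(CC)CC)[C@@H]1O[Si](CC)(CC)CC | intermediate
12 | methyl (5R)-6-[(E)-hept-1-enyl]-2-oxo-1-(phenylsulfanyl)-5-(triethylsilyloxy)-4-[2-(triethylsilyloxy)ethyl]cyclohex-3-ene-1-carboxylate (PhS trans to heptenyl) | CCCCC/C=C/C1C(Sc2ccccc2)(C(=O)OC)C(=O)C=C(CCO[Si](CC)(CC)CC)[C@@H]1O[Si](CC)(CC)CC | intermediate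
13 | methyl 4-[(E)-hept-1-enyl]-2-oxo-3-(phenylsulfanyl)-5-(triethylsilyloxy)-6-[2-(triethylsilyloxy)ethyl]-7-oxabicyclo[4.1.0]heptane-3-carboxylate (epoxide trans to the silyloxy group; silyloxy carbon R) | CCCCC/C=C/C1C(Sc2ccccc2)(C(=O)OC)C(=O)[C@H]2O[C@@]2(CCO[Si](CC)(CC)CC)[C@@H]1O[Si](CC)(CC)CC | intermediate
14 | methyl 4-[(E)-hept-1-enyl]-2-oxo-6-(2-oxoethyl)-3-(phenylsulfanyl)-5-(triethylsilyloxy)-7-oxabicyclo[4.1.0]heptane-3-carboxylate (ring configuration as in 13) | CCCCC/C=C/C1C(Sc2ccccc2)(C(=O)OC)C(=O)[C@H]2O[C@@]2(CC=O)[C@@H]1O[Si](CC)(CC)CC | intermediate (not isolated)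
15 | methyl 4-[(E)-hept-1-enyl]-6-[(2E)-4-methoxy-3-methyl-4-oxobut-2-enyl]-2-oxo-3-(phenylsulfanyl)-5-(triethylsilyloxy)-7-oxabicyclo[4.1.0]heptane-3-carboxylate (ring configuration as in 13) | CCCCC/C=C/C1C(Sc2ccccc2)(C(=O)OC)C(=O)[C@H]2O[C@@]2(C/C=C(\C)C(=O)OC)[C@@H]1O[Si](CC)(CC)CC | intermediate
16 | (2E)-4-[3-[(E)-hept-1-enyl]-4-(methoxycarbonyl)-5-oxo-4-(phenylsulfanyl)-2-(triethylsilyloxy)-7-oxabicyclo[4.1.0]heptan-1-yl]-2-methylbut-2-enoic acid (ring configuration as in 13) | CCCCC/C=C/C1C(Sc2ccccc2)(C(=O)OC)C(=O)[C@H]2O[C@@]2(C/C=C(\C)C(=O)O)[C@@H]1O[Si](CC)(CC)CC | intermediate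
17 | (2E)-4-[4-(benzenesulfinyl)-3-[(E)-hept-1-enyl]-4-(methoxycarbonyl)-5-oxo-2-(triethylsilyloxy)-7-oxabicyclo[4.1.0]heptan-1-yl]-2-methylbut-2-enoic acid (ring configuration as in 13) | CCCCC/C=C/C1C(S(=O)c2ccccc2)(C(=O)OC)C(=O)[C@H]2O[C@@]2(C/C=C(\C)C(=O)O)[C@@H]1O[Si](CC)(CC)CC | intermediate (not isolated)
18 | (2E)-4-[3-[(E)-hept-1-enyl]-4-(methoxycarbonyl)-5-oxo-2-(triethylsilyloxy)-7-oxabicyclo[4.1.0]hept-3-en-1-yl]-2-methylbut-2-enoic acid (epoxide trans to the silyloxy group; silyloxy carbon R) | CCCCC/C=C/C1=C(C(=O)OC)C(=O)[C@H]2O[C@@]2(C/C=C(\C)C(=O)O)[C@@H]1O[Si](CC)(CC)CC | intermediate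
19 | (2E)-4-[3-[(E)-hept-1-enyl]-5-hydroxy-4-(hydroxymethyl)-2-(triethylsilyloxy)-7-oxabicyclo[4.1.0]hept-3-en-1-yl]-2-methylbut-2-enoic acid (ring configuration of the target) | CCCCC/C=C/C1=C(CO)[C@H](O)[C@H]2O[C@@]2(C/C=C(\C)C(=O)O)[C@@H]1O[Si](CC)(CC)CC | intermediate
20 | (2E)-4-[(1S,2R,5S,6R)-3-[(1E)-hept-1-en-1-yl]-2,5-dihydroxy-4-(hydroxymethyl)-7-oxabicyclo[4.1.0]hept-3-en-1-yl]-2-methylbut-2-enoic acid | CCCCC/C=C/C1=C(CO)[C@H](O)[C@H]2O[C@@]2(C/C=C(\C)C(=O)O)[C@@H]1O | target

**Count.** Total steps: 12. Longest linear sequence: 10 steps (steps 1, 2 and 5–12).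

**Steps most likely to fail**

Step 5. Enamine formation may take place on the wrong α-carbon (C10), the donor may add 1,6, or the adduct may undergo retro-Michael reaction and epimerization at C6 before ring closure. The fallback sets out from 9 and comes back at 10. Ketone 9 is enolised toward its silyloxy-bearing carbon with TMSOTf/Et3N to the enol silane (Z)-1,4-bis(triethylsilyloxy)-2-(trimethylsilyloxy)but-1-ene F1. F1 then undergoes a Mukaiyama–Michael addition to 6 with Cu(OTf)2 and the enantiomer of 2,2'-isopropylidenebis(4-tert-butyl-2-oxazoline) that gives the R centre at C6 (divalent copper chelated by the two carbonyl groups of 6; CH2Cl2, hexafluoroisopropanol, −78 °C). Mild acidic work-up removes the trimethylsilyl group and gives 10, which is closed to 11 with LiCl/DBU as in step 5.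

Step 10. The keto ester 18 may lose its epoxide and aromatise through deprotonation at C6, or the sulfenic acid may add back. The fallback sets out from 16 and comes back at 19, so that 18 is never formed. Compound 16 is first reduced with i-Bu2AlH at −78 °C (ketone and ring ester) to the sulfide diol (2E)-4-[3-[(E)-hept-1-enyl]-5-hydroxy-4-(hydroxymethyl)-4-(phenylsulfanyl)-2-(triethylsilyloxy)-7-oxabicyclo[4.1.0]heptan-1-yl]-2-methylbut-2-enoic acid F2. NaIO4 in aqueous MeOH at 0 °C then gives the sulfoxide (2E)-4-[4-(benzenesulfinyl)-3-[(E)-hept-1-enyl]-5-hydroxy-4-(hydroxymethyl)-2-(triethylsilyloxy)-7-oxabicyclo[4.1.0]heptan-1-yl]-2-methylbut-2-enoic acid F3. Thermolysis (toluene, NaHCO3, 100 °C) should eliminate toward C1–H, away from the two carbinol carbons, and give 19.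

Step 11. Hydride may add in conjugate fashion to the alkylidene keto ester, attack the carboxylate, or fail to discriminate the two faces of C3. The fallback sets out from 18 and comes back at 19 and separates the two reductions. A Luche reduction (NaBH4, CeCl3·7H2O, MeOH–THF, −78 °C) touches only the ketone, from the face opposite the C5 side chain and the C6 silyloxy group, and gives the hydroxy ester (2E)-4-[3-[(E)-hept-1-enyl]-5-hydroxy-4-(methoxycarbonyl)-2-(triethylsilyloxy)-7-oxabicyclo[4.1.0]hept-3-en-1-yl]-2-methylbut-2-enoic acid F4. The ring ester of F4, now next to an aluminium alkoxide, is then reduced with i-Bu2AlH at −78 °C to 19.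

**Further compounds**

F1 | step 5 | (Z)-1,4-bis(triethylsilyloxy)-2-(trimethylsilyloxy)but-1-ene | CC[Si](CC)(CC)OCC/C(O[Si](C)(C)C)=C/O[Si](CC)(CC)CC
F2 | step 10 | (2E)-4-[3-[(E)-hept-1-enyl]-5-hydroxy-4-(hydroxymethyl)-4-(phenylsulfanyl)-2-(triethylsilyloxy)-7-oxabicyclo[4.1.0]heptan-1-yl]-2-methylbut-2-enoic acid | CCCCC/C=C/C1C(Sc2ccccc2)(CO)[C@H](O)[C@H]2O[C@@]2(C/C=C(\C)C(=O)O)[C@@H]1O[Si](CC)(CC)CC
F3 | step 10 | (2E)-4-[4-(benzenesulfinyl)-3-[(E)-hept-1-enyl]-5-hydroxy-4-(hydroxymethyl)-2-(triethylsilyloxy)-7-oxabicyclo[4.1.0]heptan-1-yl]-2-methylbut-2-enoic acid | CCCCC/C=C/C1C(S(=O)c2ccccc2)(CO)[C@H](O)[C@H]2O[C@@]2(C/C=C(\C)C(=O)O)[C@@H]1O[Si](CC)(CC)CC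
F4 | step 11 | (2E)-4-[3-[(E)-hept-1-enyl]-5-hydroxy-4-(methoxycarbonyl)-2-(triethylsilyloxy)-7-oxabicyclo[4.1.0]hept-3-en-1-yl]-2-methylbut-2-enoic acid | CCCCC/C=C/C1=C(C(=O)OC)[C@H](O)[C@H]2O[C@@]2(C/C=C(\C)C(=O)O)[C@@H]1O[Si](CC)(CC)CC
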